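The oxolane ring O–C7–C8–C9–C10 (chain numbering C1–C15 from the alkyne terminus) is disconnected at C8–C9 and O–C10. C5–C8, with stereocentres C6 and C7, map onto C2-symmetric (S,S)-diepoxybutane; C9–C15 is a silyl-capped diyne. In one operation its lithium diynide opens one oxirane at the unsubstituted ring methylene C8, and the freed C7 hydroxyl adds 5-endo-dig across C9≡C10 under gold catalysis, closing a 2-alkynyl-4,5-dihydrofuran. The step exploits the CH2 group C8 flanked by the C7–O stereocentre. The enol ether then takes Br (C9) and H (C10) anti, the second oxirane brings C1–C4, and one Lindlar hydrogenation sets both Z-alkenes.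

Key step: step 3

Assumption: (3S)-pent-1-yn-3-ol, (bromoethynyl)trimethylsilane and (S,S)-1,2:3,4-diepoxybutane are taken as purchasable single compounds; carbon labels C1–C15 follow the target chain.

Step 1
Reactants: 1 (3S)-pent-1-yn-3-ol; 2 (bromoethynyl)trimethylsilane
Product: 3 (3S)-7-(trimethylsilyl)hepta-4,6-diyn-3-ol
Conditions: CuCl (5 mol%), NH2OH·HCl, n-BuNH2, H2O/CH2Cl2, 0 °C
Reagents that add atoms: none
Why: Cadiot–Chodkiewicz coupling: the copper acetylide of 1 should couple with bromoalkyne 2 to give the unsymmetrical 1,3-diyne (C10–C11 bond) without touching the C13 carbinol stereocentre.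

Step 2
Reactants: 3 (3S)-7-(trimethylsilyl)hepta-4,6-diyn-3-ol
Product: 4 tert-butyl(dimethyl){[(3S)-7-(trimethylsilyl)hepta-4,6-diyn-3-yl]oxy}silane
Conditions: TBSCl, imidazole, DMF, 23 °C
Reagents that add atoms: tert-butyldimethylsilyl chloride, CC(C)(C)[Si](C)(C)Cl
Why: Imidazole-promoted silyl ether formation should mask the C13 hydroxyl against MeLi, BF3 and the later chlorination.

Step 3
Reactants: 4 tert-butyl(dimethyl){[(3S)-7-(trimethylsilyl)hepta-4,6-diyn-3-yl]oxy}silane; 5 (2S,2'S)-2,2'-bioxirane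
Product: 8 tert-butyl(dimethyl){[(3S)-1-{(5S)-5-[(2S)-oxiran-2-yl]-4,5-dihydrofuran-2-yl}pent-1-yn-3-yl]oxy}silane, via lithium diynide 6 (not isolated), via epoxy alcohol 7 (not isolated)
Conditions: 4, MeLi·LiBr, THF, 0 → 23 °C; −78 °C, BF3·OEt2, then 5 (3 equiv); aq NaHCO3, THF and excess 5 evaporated, crude 7 in CH2Cl2 (no purification), Ph3PAuNTf2 (2 mol%), 23 °C; Et3N quench
Reagents that add atoms: none
Why: MeLi cleaves the C–Si bond of 4 to give diynide 6, which under BF3 activation opens one oxirane of 5 by SN2 attack at the terminal carbon C8 (C8–C9 bond) and leaves C7 untouched; Ph3PAuNTf2 then activates C9≡C10 of 7, the C7 hydroxyl adds at C10 anti to gold (O–C10 bond), and protodeauration gives the enol ether. The closest known reaction types are the BF3-promoted alkynylation of terminal epoxides and the gold-catalysed cycloisomerisation of 3-alkyn-1-ols, telescoped here into a formal (3+2) annulation of the O–C7–C8 unit onto an alkyne. The oxolane ring closes in the 5-endo-dig mode, the only five-membered option, since attack at C9 would give an oxetane. No new stereocentre is formed: C6 and C7 come from 5, C13 from 1, and C9 and C10 stay sp2 for steps 4 and 7. The step needs mono-opening (both oxiranes of 5 are homotopic and an excess of volatile 5 limits double addition), terminal regioselectivity (steric control under BF3) and the hydroxyl rather than the oxirane oxygen as nucleophile (the alcohol is the better donor, and no free alkoxide is present that could trigger a Payne shift).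

Step 4
Reactants: 8 tert-butyl(dimethyl){[(3S)-1-{(5S)-5-[(2S)-oxiran-2-yl]-4,5-dihydrofuran-2-yl}pent-1-yn-3-yl]oxy}silane
Product: 9 {[(3S)-1-{(2R,3R,5S)-3-bromo-2-methoxy-5-[(2S)-oxiran-2-yl]oxolan-2-yl}pent-1-yn-3-yl]oxy}(tert-butyl)dimethylsilane
Conditions: NBS, MeOH, NaHCO3, CH2Cl2, −78 → −40 °C
Reagents that add atoms: N-bromosuccinimide, O=C1CCC(=O)N1Br; methanol, CO
Why: Bromoalkoxylation (haloetherification) of the enol ether: Br+ should add to the nucleophilic carbon C9 on the ring face opposite the C7 oxiranyl group and methanol should trap the oxocarbenium ion at C10 anti to bromine, so C9 is set by 1,3-induction from C7 and C10 by anti addition.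

Step 5
Reactants: 9 {[(3S)-1-{(2R,3R,5S)-3-bromo-2-methoxy-5-[(2S)-oxiran-2-yl]oxolan-2-yl}pent-1-yn-3-yl]oxy}(tert-butyl)dimethylsilane; 10 1,4-bis(trimethylsilyl)buta-1,3-diyne
Product: 12 (1S)-1-[(2S,4R,5R)-4-bromo-5-{(3S)-3-[(tert-butyldimethylsilyl)oxy]pent-1-yn-1-yl}-5-methoxyoxolan-2-yl]-6-(trimethylsilyl)hexa-3,5-diyn-1-ol, via lithium silylbutadiynide 11 (not isolated)
Conditions: 10, MeLi·LiBr, THF, 23 °C; −78 °C, BF3·OEt2, then 9, −78 °C
Reagents that add atoms: none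
Why: BF3-promoted alkynylation of a terminal epoxide: diynide 11, freed from 10 by MeLi, should open the oxirane at its CH2 terminus C5 by SN2, which leaves the C6 carbinol (S) unchanged and should spare the bromine-deactivated ketal at −78 °C.

Step 6
Reactants: 12 (1S)-1-[(2S,4R,5R)-4-bromo-5-{(3S)-3-[(tert-butyldimethylsilyl)oxy]pent-1-yn-1-yl}-5-methoxyoxolan-2-yl]-6-(trimethylsilyl)hexa-3,5-diyn-1-ol
Product: 13 {[(3S)-1-{(2R,3R,5S)-3-bromo-5-[(1R)-1-chloro-6-(trimethylsilyl)hexa-3,5-diyn-1-yl]-2-methoxyoxolan-2-yl}pent-1-yn-3-yl]oxy}(tert-butyl)dimethylsilane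
Conditions: CCl4, (n-C8H17)3P, pyridine, toluene, 60 °C
Reagents that add atoms: tetrachloromethane, ClC(Cl)(Cl)Cl
Why: Appel-type chlorination: the alkoxyphosphonium ion of the C6 alcohol should be displaced by chloride with SN2 inversion, turning the (6S)-alcohol into the (6R)-chloride anti to the C7–O bond.

Step 7
Reactants: 13 {[(3S)-1-{(2R,3R,5S)-3-bromo-5-[(1R)-1-chloro-6-(trimethylsilyl)hexa-3,5-diyn-1-yl]-2-methoxyoxolan-2-yl}pent-1-yn-3-yl]oxy}(tert-butyl)dimethylsilane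
Product: 14 {[(3S)-1-{(2R,3R,5S)-3-bromo-5-[(1R)-1-chloro-6-(trimethylsilyl)hexa-3,5-diyn-1-yl]oxolan-2-yl}pent-1-yn-3-yl]oxy}(tert-butyl)dimethylsilane
Conditions: Et3SiH, Me3SiOTf (0.2 equiv), CH2Cl2, −78 → −40 °C
Reagents that add atoms: none
Why: Ionic reduction of a ketal (silane addition to a cyclic oxocarbenium ion): Me3SiOTf should ionise the C10–OMe bond and Et3SiH should deliver hydride to C10 anti to the neighbouring C9 bromine, which sets C10 with the alkynyl group cis to Br and trans to the C7 side chain.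

Step 8
Reactants: 14 {[(3S)-1-{(2R,3R,5S)-3-bromo-5-[(1R)-1-chloro-6-(trimethylsilyl)hexa-3,5-diyn-1-yl]oxolan-2-yl}pent-1-yn-3-yl]oxy}(tert-butyl)dimethylsilane
Product: 15 {[(1Z,3S)-1-{(2R,3R,5S)-3-bromo-5-[(1R,3Z)-1-chloro-6-(trimethylsilyl)hex-3-en-5-yn-1-yl]oxolan-2-yl}pent-1-en-3-yl]oxy}(tert-butyl)dimethylsilane
Conditions: H2 (1 atm), Pd/CaCO3 poisoned with Pb(OAc)2, quinoline, EtOAc, 23 °C, stopped after 2 equiv H2
Reagents that add atoms: none
Why: Lindlar semi-hydrogenation: syn addition of H2 should convert the C11≡C12 and C3≡C4 triple bonds into the two Z-alkenes while the C1≡C2 triple bond is shielded by its Me3Si cap.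

Step 9
Reactants: 15 {[(1Z,3S)-1-{(2R,3R,5S)-3-bromo-5-[(1R,3Z)-1-chloro-6-(trimethylsilyl)hex-3-en-5-yn-1-yl]oxolan-2-yl}pent-1-en-3-yl]oxy}(tert-butyl)dimethylsilane
Product: 16 (1Z,3S)-1-{(2R,3R,5S)-3-bromo-5-[(1R,3Z)-1-chlorohex-3-en-5-yn-1-yl]oxolan-2-yl}pent-1-en-3-ol
Conditions: n-Bu4NF, AcOH, THF, 0 → 23 °C
Reagents that add atoms: none
Why: Fluoride-mediated desilylation: buffered n-Bu4NF should cleave both the O–Si bond at C13 and the C(sp)–Si bond at C1, the acetic acid buffer suppressing E2 loss of HBr or HCl.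

Step 10
Reactants: 16 (1Z,3S)-1-{(2R,3R,5S)-3-bromo-5-[(1R,3Z)-1-chlorohex-3-en-5-yn-1-yl]oxolan-2-yl}pent-1-en-3-ol
Product: 17 (2R,3R,5S)-3-bromo-2-[(1Z,3R)-3-bromopent-1-en-1-yl]-5-[(1R,3Z)-1-chlorohex-3-en-5-yn-1-yl]oxolane
Conditions: CBr4, PPh3, 2,6-di-tert-butylpyridine, CH2Cl2, −20 → 0 °C
Reagents that add atoms: tetrabromomethane, BrC(Br)(Br)Br
Why: Appel bromination: the alkoxyphosphonium ion of the (13S)-allylic alcohol should be displaced by bromide at low temperature with SN2 inversion to give the (13R)-bromide with the Z-alkene intact.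

Compound list
1 | (3S)-pent-1-yn-3-ol | C#C[C@@H](O)CC | starting material
2 | (bromoethynyl)trimethylsilane | C[Si](C)(C)C#CBr | starting material
3 | (3S)-7-(trimethylsilyl)hepta-4,6-diyn-3-ol | C[Si](C)(C)C#CC#C[C@@H](O)CC | intermediate
4 | tert-butyl(dimethyl){[(3S)-7-(trimethylsilyl)hepta-4,6-diyn-3-yl]oxy}silane | C[Si](C)(C)C#CC#C[C@@H](O[Si](C)(C)C(C)(C)C)CC | intermediate
5 | (2S,2'S)-2,2'-bioxirane, (S,S)-1,2:3,4-diepoxybutane | C1O[C@@H]1[C@@H]1CO1 | starting material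
6 | lithium (5S)-5-[(tert-butyldimethylsilyl)oxy]hepta-1,3-diyn-1-ide | [Li]C#CC#C[C@@H](O[Si](C)(C)C(C)(C)C)CC | intermediate
7 | (1S,7S)-7-[(tert-butyldimethylsilyl)oxy]-1-[(2S)-oxiran-2-yl]nona-3,5-diyn-1-ol | C1O[C@@H]1[C@@H](O)CC#CC#C[C@@H](O[Si](C)(C)C(C)(C)C)CC | intermediate
8 | tert-butyl(dimethyl){[(3S)-1-{(5S)-5-[(2S)-oxiran-2-yl]-4,5-dihydrofuran-2-yl}pent-1-yn-3-yl]oxy}silane | C1O[C@@H]1[C@@H]1CC=C(C#C[C@@H](O[Si](C)(C)C(C)(C)C)CC)O1 | intermediate
9 | {[(3S)-1-{(2R,3R,5S)-3-bromo-2-methoxy-5-[(2S)-oxiran-2-yl]oxolan-2-yl}pent-1-yn-3-yl]oxy}(tert-butyl)dimethylsilane (Br trans to oxiranyl, OMe trans to Br) | C1O[C@@H]1[C@@H]1C[C@@H](Br)[C@@](OC)(C#C[C@@H](O[Si](C)(C)C(C)(C)C)CC)O1 | intermediate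
10 | 1,4-bis(trimethylsilyl)buta-1,3-diyne | C[Si](C)(C)C#CC#C[Si](C)(C)C | starting material
11 | lithium 4-(trimethylsilyl)buta-1,3-diyn-1-ide | [Li]C#CC#C[Si](C)(C)C | intermediate
12 | (1S)-1-[(2S,4R,5R)-4-bromo-5-{(3S)-3-[(tert-butyldimethylsilyl)oxy]pent-1-yn-1-yl}-5-methoxyoxolan-2-yl]-6-(trimethylsilyl)hexa-3,5-diyn-1-ol | C[Si](C)(C)C#CC#CC[C@H](O)[C@@H]1C[C@@H](Br)[C@@](OC)(C#C[C@@H](O[Si](C)(C)C(C)(C)C)CC)O1 | intermediate
13 | {[(3S)-1-{(2R,3R,5S)-3-bromo-5-[(1R)-1-chloro-6-(trimethylsilyl)hexa-3,5-diyn-1-yl]-2-methoxyoxolan-2-yl}pent-1-yn-3-yl]oxy}(tert-butyl)dimethylsilane | C[Si](C)(C)C#CC#CC[C@@H](Cl)[C@@H]1C[C@@H](Br)[C@@](OC)(C#C[C@@H](O[Si](C)(C)C(C)(C)C)CC)O1 | intermediate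
14 | {[(3S)-1-{(2R,3R,5S)-3-bromo-5-[(1R)-1-chloro-6-(trimethylsilyl)hexa-3,5-diyn-1-yl]oxolan-2-yl}pent-1-yn-3-yl]oxy}(tert-butyl)dimethylsilane | C[Si](C)(C)C#CC#CC[C@@H](Cl)[C@@H]1C[C@@H](Br)[C@@H](C#C[C@@H](O[Si](C)(C)C(C)(C)C)CC)O1 | intermediate
15 | {[(1Z,3S)-1-{(2R,3R,5S)-3-bromo-5-[(1R,3Z)-1-chloro-6-(trimethylsilyl)hex-3-en-5-yn-1-yl]oxolan-2-yl}pent-1-en-3-yl]oxy}(tert-butyl)dimethylsilane | C[Si](C)(C)C#C/C=C\C[C@@H](Cl)[C@@H]1C[C@@H](Br)[C@@H](/C=C\[C@@H](O[Si](C)(C)C(C)(C)C)CC)O1 | intermediate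
16 | (1Z,3S)-1-{(2R,3R,5S)-3-bromo-5-[(1R,3Z)-1-chlorohex-3-en-5-yn-1-yl]oxolan-2-yl}pent-1-en-3-ol | C#C/C=C\C[C@@H](Cl)[C@@H]1C[C@@H](Br)[C@@H](/C=C\[C@@H](O)CC)O1 | intermediate
17 | (2R,3R,5S)-3-bromo-2-[(1Z,3R)-3-bromopent-1-en-1-yl]-5-[(1R,3Z)-1-chlorohex-3-en-5-yn-1-yl]oxolane | C#C/C=C\C[C@@H](Cl)[C@@H]1C[C@@H](Br)[C@@H](/C=C\[C@H](Br)CC)O1 | target

Total step count: 10. Longest linear sequence: 10 steps (1 → 17).

Steps most likely to fail

Step 3. What may go wrong: opening of both oxiranes of 5, or, in the gold stage, attack of the oxirane oxygen on the activated alkyne and acid-promoted hydration of the enol ether. The fallback sets out from 1 and 5 and comes back at 8; it makes the same two ring bonds by enolate annulation to a lactone. 1 is silylated (TBSCl, imidazole, DMF) to tert-butyl(dimethyl)[(3S)-pent-1-yn-3-yloxy]silane F1. Excess 5 is opened at C8 by the lithium enolate of ethyl acetate (LiN(iPr)2, Et2AlCl, THF, −78 °C) to ethyl (4S)-4-hydroxy-4-[(2S)-oxiran-2-yl]butanoate F2. F2 lactonises (pyridinium p-toluenesulfonate, toluene, 50 °C) to (5S)-5-[(2S)-oxiran-2-yl]oxolan-2-one F3. The lithium acetylide of F1 (n-BuLi, THF, −78 °C) adds to F3 to give the hemiketal (5S)-2-{(3S)-3-[(tert-butyldimethylsilyl)oxy]pent-1-yn-1-yl}-5-[(2S)-oxiran-2-yl]oxolan-2-ol F4, and dehydration (MsCl, Et3N, CH2Cl2, 0 °C) should give 8.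

Step 7. What may go wrong: slow ionisation of the ketal beside the C–Br bond, hydride attack on the wrong face of the oxocarbenium ion, or loss of HBr from it. The fallback sets out from 12 and comes back at 14; it delivers the hydride intramolecularly from a silicon tether on the C7 side chain. 12 is silylated at the C6 oxygen (Me2SiHCl, Et3N, CH2Cl2, 0 °C) to the O6-dimethylsilyl ether of 12 F5. Me3SiOTf (CH2Cl2, −78 °C) ionises the ketal and the tethered Si–H, held on the face of the C7 substituent, should transfer hydride to C10 (intramolecular ionic hydrosilylation). Aqueous AcOH work-up frees (1S)-1-[(2S,4R,5R)-4-bromo-5-{(3S)-3-[(tert-butyldimethylsilyl)oxy]pent-1-yn-1-yl}oxolan-2-yl]-6-(trimethylsilyl)hexa-3,5-diyn-1-ol F6, which is chlorinated with inversion under the conditions of step 6 to give 14.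

Step 10. What may go wrong: allylic transposition (SN2′ attack at C11) or ionisation of the activated (Z)-allylic alcohol, with loss of configuration at C13 and of alkene geometry. The fallback sets out from 14 and comes back at 17; it installs the bromide at the propargylic stage, before the alkene exists. 14 is desilylated at oxygen only (HF·pyridine, THF, 0 °C) to (3S)-1-{(2R,3R,5S)-3-bromo-5-[(1R)-1-chloro-6-(trimethylsilyl)hexa-3,5-diyn-1-yl]oxolan-2-yl}pent-1-yn-3-ol F7. CBr4/PPh3 (CH2Cl2, −20 °C) should give, with inversion, (2R,3R,5S)-3-bromo-2-[(3R)-3-bromopent-1-yn-1-yl]-5-[(1R)-1-chloro-6-(trimethylsilyl)hexa-3,5-diyn-1-yl]oxolane F8. Semi-hydrogenation under the conditions of step 8 gives (2R,3R,5S)-3-bromo-2-[(1Z,3R)-3-bromopent-1-en-1-yl]-5-[(1R,3Z)-1-chloro-6-(trimethylsilyl)hex-3-en-5-yn-1-yl]oxolane F9, and K2CO3 in MeOH at 0 °C removes the C1 silyl group to give 17.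

Further compounds
F1 | step 3 | tert-butyl(dimethyl)[(3S)-pent-1-yn-3-yloxy]silane | C#C[C@@H](O[Si](C)(C)C(C)(C)C)CC
F2 | step 3 | ethyl (4S)-4-hydroxy-4-[(2S)-oxiran-2-yl]butanoate | CCOC(=O)CC[C@H](O)[C@@H]1CO1
F3 | step 3 | (5S)-5-[(2S)-oxiran-2-yl]oxolan-2-one | O=C1CC[C@@H]([C@@H]2CO2)O1
F4 | step 3 | (5S)-2-{(3S)-3-[(tert-butyldimethylsilyl)oxy]pent-1-yn-1-yl}-5-[(2S)-oxiran-2-yl]oxolan-2-ol (anomer mixture) | OC1(C#C[C@@H](O[Si](C)(C)C(C)(C)C)CC)CC[C@@H]([C@@H]2CO2)O1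
F5 | step 7 | O6-dimethylsilyl ether of 12 | C[Si](C)(C)C#CC#CC[C@H](O[SiH](C)C)[C@@H]1C[C@@H](Br)[C@@](OC)(C#C[C@@H](O[Si](C)(C)C(C)(C)C)CC)O1
F6 | step 7 | (1S)-1-[(2S,4R,5R)-4-bromo-5-{(3S)-3-[(tert-butyldimethylsilyl)oxy]pent-1-yn-1-yl}oxolan-2-yl]-6-(trimethylsilyl)hexa-3,5-diyn-1-ol | C[Si](C)(C)C#CC#CC[C@H](O)[C@@H]1C[C@@H](Br)[C@@H](C#C[C@@H](O[Si](C)(C)C(C)(C)C)CC)O1
F7 | step 10 | (3S)-1-{(2R,3R,5S)-3-bromo-5-[(1R)-1-chloro-6-(trimethylsilyl)hexa-3,5-diyn-1-yl]oxolan-2-yl}pent-1-yn-3-ol | C[Si](C)(C)C#CC#CC[C@@H](Cl)[C@@H]1C[C@@H](Br)[C@@H](C#C[C@@H](O)CC)O1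
F8 | step 10 | (2R,3R,5S)-3-bromo-2-[(3R)-3-bromopent-1-yn-1-yl]-5-[(1R)-1-chloro-6-(trimethylsilyl)hexa-3,5-diyn-1-yl]oxolane | C[Si](C)(C)C#CC#CC[C@@H](Cl)[C@@H]1C[C@@H](Br)[C@@H](C#C[C@H](Br)CC)O1
F9 | step 10 | (2R,3R,5S)-3-bromo-2-[(1Z,3R)-3-bromopent-1-en-1-yl]-5-[(1R,3Z)-1-chloro-6-(trimethylsilyl)hex-3-en-5-yn-1-yl]oxolane | C[Si](C)(C)C#C/C=C\C[C@@H](Cl)[C@@H]1C[C@@H](Br)[C@@H](/C=C\[C@H](Br)CC)O1
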